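All runs stem from a simulated flask for substances that don't exist; scatter was added.

The vessel is closed, stirred and held at a fixed temperature, and the flasks asked about take much less E than L, 2.0 mM against 0.40 M.

| flask | L | E | temperature | remark | time |
|---|---|---|---|---|---|
| eta | 0.40 M | 2.8 mM | 1 °C | run made earlier |  |
| beta | 0.40 M | 4.4 mM | 26 °C | run made earlier |  |
| south | 0.40 M | 2.0 mM | −10 °C |  | 12 min |
| north-west | 0.40 M | 2.0 mM | 20 °C |  | 12 min |
| east | 0.40 M | 2.0 mM | 5 °C |  | 12 min |
| south-east | 0.40 M | 2.0 mM | 35 °C |  | 12 min |

eta run (percent of the L charged)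

| time / min | J / % | L / % |
|---|---|---|
| 0.417 | 4 | 95 |
| 1.33 | 7 | 89 |
| 2.00 | 12 | 83 |
| 3.00 | 12 | 79 |
| 5.00 | 19 | 67 |

beta run (percent of the L charged)

| time / s | J / % | L / % |
|---|---|---|
| 10.0 | 8 | 88 |
| 20.0 | 12 | 77 |
| 30.0 | 18 | 66 |
| 50.0 | 22 | 48 |
| 80.0 | 22 | 37 |

(standard deviation of a reading: 1.5 percentage points)

1. the flask with the highest amount of J, in percent of the L charged ("all alike" if they lie within 1.5 percentage points) (south / north-west / east / south-east / all alike)
2. final J, as a percentage of the L charged, in south
3. final J, as a percentage of the L charged, in north-west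
4. final J, as a percentage of the L charged, in east
5. final J, as a percentage of the L charged, in south-east

Write the balance of E first. E stands on both sides of its steps, so it stays at its charge and L should fall pseudo-first-order. The logarithm of L charged over L left then grows with E times time at a given temperature, and I call it the dose. Eta reads 0.400 at its last point and beta 0.994. Taken per E and time, these two readings give an activation energy near 48.5 kJ mol⁻¹.

East looks much like eta, with a temperature of 5 °C against 1 °C. But it has 2.0 mM of E against 2.8 mM and runs 12 min against 5.00 min, so with all of these settings taken together its dose comes to 0.932. That dose, the reckoned logarithm of L charged over L left, is larger than eta's. I therefore expect 39.4% of the L left in east, against 67% in eta.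

In eta, J is about 57.6% of the L lost, so east should make about 34.9% of J. But J → Q has no E in it, and east runs longer than eta, so some of that J should go on to Q. East should end below that figure.

South has a reckoned dose of 0.282, which should make about 14.1% of J. North-west and south-east take 2.73 and 7.19, both beyond beta's dose. Beta's last two readings of J were 22% and 22%, while its L read 48% and then 37%. I commit to east.

The forecast names east, with 14.5% in south, 8% in north-west, 29% in east and 0.1% in south-east: “East wins.”

The flasks give 14.5% of J in south, 6.57% in north-west, 23.2% in east and 0.940% in south-east, so east holds the most.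

    L + E ⇌ J + E, rate k1*[L]*[E] forward; the back reaction follows from the equilibrium constant (K = 1.50, k = 28.0 M⁻¹ min⁻¹, Ea = 49.0 kJ mol⁻¹, ΔH = 27.0 kJ mol⁻¹)
    J → Q (k = 0.0660 min⁻¹, Ea = 79.0 kJ mol⁻¹)
    L + E ⇌ Z + E, rate k3*[L]*[E] forward; the back reaction follows from the equilibrium constant (K = 1.40, k = 15.0 M⁻¹ min⁻¹, Ea = 53.0 kJ mol⁻¹, ΔH = −1.00 kJ mol⁻¹)
    (constants at 5 °C)

East holds 43.0% of L against the 39.4% reckoned, and its J and Q together come to 36.5% against the 34.9% reckoned as made. Now take a flask like south-east but kept at 10 °C. Its dose is 1.35, which gives 25.9% of L left and 42.7% of J made. That flask holds 31% of L after 12.0 min, with 19.7% of J and 25.5% of Q.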